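## The problem

Target 40 is an achiral chain of seven benzene rings (A to G) joined by six diaryl ether oxygens and carrying eighteen free hydroxyls. There is no stereocentre to set or to exert control, so the whole task is to place twenty-four oxygens on forty-two carbons in the right order. Rings B, D and F are 3,5-dihydroxy-1,4-phenylenedioxy units, and rings A and G are trihydroxyphenyl caps. All five have an oxygen para to an ether link, a pattern that a para-formyl aryl fluoride can deliver (fluoride displacement, then exchange of the formyl group for oxygen). Rings C and E are the hard part: each has five contiguous oxygens (C1 ether to the inner ring, C2 ether to the outer ring, C3, C4 and C5 hydroxyls) and a single C6–H. Such a ring is too electron-rich to act as an SNAr electrophile and too crowded for selective oxygenation of a preformed arene. Every ether oxygen is flanked by ortho oxygens on at least one side, so each C–O coupling joins hindered, electron-rich partners. The free polyphenol, with its pyrogallol-type rings, oxidises easily in air and base, so all hydroxyls must stay masked to the last step by groups that tolerate alkyllithiums, peracid, HBr and heat. The enabling feature is that C2 to C5 of ring C (and of ring E), with their oxygens, are the four carbons of a squaric ester, while C1 (with its ether oxygen) and C6–H are the two carbons of a 1-(aryloxy)vinyl group. The ring can therefore be closed through the C5–C6 bond with all five oxygens in place and the two para oxygens (C2 and C5) told apart.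

## Retrosynthesis

**40 to 39.** The eighteen O–CH3 bonds are cut last in the forward sense, so 40 comes from its octadecamethyl ether 39. Methyl is preferred to benzyl or silyl because the oxygenated building blocks are sold as methyl ethers and methyl ethers ignore every reagent the route uses. The price is one exhaustive ether cleavage that must leave the six diaryl ether bonds alone. Compound 39 is no simpler in skeleton, but it is stable to air and chromatography.

**39 to 37 and 38.** The ether bond between ring F (O on C4) and C1 of ring G is cut, giving hexamer phenol 37 and 5-iodo-1,2,3-trimethoxybenzene 38. Ring G carries no further ether, so it can enter complete in one copper-catalysed coupling. Fluoride displacement would need an activating group on ring G and a second step to convert it. The forward coupling must accept a phenol flanked by two methoxy groups.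

**37 to 34 and 2.** The bond between the oxygen on C2 of ring E and C1 of ring F is cut, through aldehyde 35 and formate 36, giving pentamer silyl ether 34 and fluoroaldehyde 2. The para-formyl group of 2 activates the fluoride and is afterwards exchanged for the oxygen that ring F needs at C4. Cutting on the ring E side of the same oxygen is not possible, because a pentaoxygenated ring is no SNAr electrophile. The forward step asks a phenoxide with an ortho aryloxy and an ortho methoxy group to attack.

**34 to 22 (ring E).** Methyl ether 34 comes from phenol 33, and ring E of 33 is opened across C5–C6 to cyclobutenone 30. Compound 30 is divided into bromovinyl ether 27 and dimethyl squarate 12, and 27 goes back through ynol ether 26 and dichlorovinyl ether 23 to tetramer phenol 22 and trichloroethylene 6. The reasoning is the same as for ring C below; using one method twice is what keeps the route uniform.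

**22 to 19 and 2.** The ether bond between ring C (O on C2) and C1 of ring D is cut, through aldehyde 20 and formate 21, giving trimer silyl ether 19 and a second molecule of 2. The argument is the same as for ring F.

**19 to 15 (key disconnection, ring C).** Methyl ether 19 comes from phenol 18, in which C5–OH is free and C2–O is silylated. Ring C of 18 is opened retrosynthetically at C5–C6 and reclosed between C2 and C5 to give cyclobutenone 15. This is preferred to any ether-bond cut at ring C because it removes the pentaoxygenated arene altogether: 15 holds one small ring and no crowded arene. The forward cascade must open the four-membered ring with the capped oxygen turning outward and then close six carbons. A silyl cap is chosen over an acetal because it can be installed in the flask that makes the carbinol and is removed by the same fluoride that promotes the next ether formation.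

**15 to 11 and 12.** The bond between the carbinol carbon (future C2) and the vinyl carbon bearing the aryloxy group (future C1) is cut, giving squarate 12 and the vinyllithium 13 derived from bromide 11. Addition to one of two equivalent carbonyls of 12 needs no regiocontrol, and capping alkoxide 14 decides which para oxygen is later free.

**11 to 5 and 6.** Bromide 11 is the HBr adduct of ynol ether 10, which comes from dichlorovinyl ether 7, made from A–B phenol 5 and 6. A bromide is preferred to direct deprotonation of an aryl vinyl ether because rings A and B carry ring hydrogens between two oxygens that an alkyllithium would remove competitively. Bromine–lithium exchange is faster than any such metalation.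

**5 to 1 and 2.** Phenol 5 comes through formate 4 from aldehyde 3, and the A–B ether bond of 3 is cut to 2,4,6-trimethoxyphenol 1 and fluoroaldehyde 2. This is the same displacement and oxidation used for rings D and F, so three of the seven rings come from one purchased aldehyde.

## Roads not taken

**Alternative 1:** The cut removes both ether bonds of ring C at once (C1–O to ring B and C2–O to ring D). Forward, the cationic cyclopentadienylruthenium complex A1 of 1,2-dichloro-3,4,5-trimethoxybenzene would take the phenoxide of 5 and then the phenoxide of the D–E–F–G tetramer A2. This gives the metal-bound permethyl heptamer A3, from which the metal is released by photolysis in acetonitrile.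
- Merits: it is convergent (dimer plus tetramer), the SNAr is known for electron-rich chloroarenes once bound to the CpRu cation, and ring C enters as a simple arene.
- Weak points: the two chlorides of A1 differ only in their neighbours (H versus OMe), so the order of entry rests on a steric preference. The second displacement must occur next to a new bulky aryloxy group, on a complex made less electrophilic by the first donor, with the larger nucleophile. The metal is stoichiometric. A2 contains ring E, so the pentaoxygenated-ring problem returns inside the fragment.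
- Comparison: this road is better in convergence and avoids cryogenic organolithium chemistry. The chosen plan sets against that a ring C whose oxygen positions are fixed by the connectivity of 15, and one method that serves rings C and E alike.

**Alternative 2:** The cut is one C–C bond of ring A, unfolding it into triketide A4, a dimethyl 2-aryloxy-3,5-dioxoheptanedioate whose aryl group is the permethylated B–G hexamer. Methoxide (NaOMe or Mg(OMe)2) would form the C6 enolate, which attacks the C1 ester carbonyl. Aromatisation gives A5, the heptamer with ring A as a free triol bearing a methyl ester.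
- Merits: it mirrors the polyketide origin of phloroglucinol, uses no transition metal, and leaves three fewer methyl ethers to cleave.
- Weak points: ring A is the one ring that can be bought complete (as 1), so nothing hard is solved. The whole hexamer, with both pentaoxygenated rings, must already exist and then be alkylated on oxygen by a sensitive halo-dioxo diester. Open-chain 3,5-dioxo esters tend to close through oxygen to hydroxypyrones or by aldol paths. The ester of A5 costs a hydrolysis and a decarboxylation on an oxidisable triol.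
- Comparison: it is a neat ending for ring A alone and better in the number of final deprotections. The chosen plan instead spends its ring-forming step on the rings that cannot be bought.

**Alternative 3:** The cut removes two C–C bonds of ring D (C2–C3 and C1–C6) and divides the chain into two trimers. These are the ethynyl ether A6 on the C2 oxygen of ring C of an A–B–C trimer, and the 4-aryloxy-3-ethoxycyclobutenone A7 bearing the E–F–G trimer. On heating, A7 opens to a vinylketene that adds to the ynol ether. The new cyclobutenone opens and closes by a 6-electron electrocyclization to give A8, with ring D as 3-hydroxy-5-ethoxy and both its ether links in place.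
- Merits: it is the most convergent of the four plans, the benzannulation has reliable regiochemistry with alkoxyalkynes, and there is no hindered intermolecular C–O coupling at the C–D and D–E junctions.
- Weak points: it builds ring D, which fluoroaldehyde 2 supplies in two routine steps, while rings C and E (one in each trimer) still need another method. A7 needs an aryloxy group on the sp3 carbon of a cyclobutenone, for which a pentaoxygenated phenol would have to displace a halide on a ring prone to opening. Two ketenes are generated at 80–160 °C among many nucleophilic arenes.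
- Comparison: convergence and longest linear sequence are clearly better, and A6 is the same kind of ynol ether as 10 and 26. The chosen plan is linear and longer, but uses one cyclobutenone type, made in a single flask from 12, and applies its pericyclic step to the hard rings.

Key step: step 7

## Conventions and assumptions

- Ring positions: in rings B, D and F, C1 carries the ether oxygen toward ring A and C4 the one toward ring G. In rings C and E, C1 carries the ether oxygen toward ring A, C2 the one toward ring G, and C6 is the only CH.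
- Assumption: phenol 1 is taken as a catalogue compound. Adducts 15 and 30 each have one stereocentre that disappears on rearrangement, so both are made and used as racemates.

## Route

Step 1
Reactants: 1 2,4,6-trimethoxyphenol; 2 4-fluoro-2,6-dimethoxybenzaldehyde
Product: 3 2,6-dimethoxy-4-(2,4,6-trimethoxyphenoxy)benzaldehyde
Conditions: K2CO3, DMF, 110 °C, argon
Reagents that add atoms: none
Why: SNAr by addition–elimination; the para-formyl group stabilises the Meisenheimer intermediate and fluoride is the best leaving group for this mechanism, while the 2,6-dimethoxyphenoxide is hindered but strongly nucleophilic.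

Step 2
Reactants: 3 2,6-dimethoxy-4-(2,4,6-trimethoxyphenoxy)benzaldehyde
Product: 5 2,6-dimethoxy-4-(2,4,6-trimethoxyphenoxy)phenol (A–B phenol), via aryl formate 4 (not isolated)
Conditions: mCPBA, CH2Cl2, 0 °C to rt; NaHCO3 wash; then K2CO3 (cat.), MeOH, rt
Reagents that add atoms: 3-chloroperoxybenzoic acid, O=C(OO)c1cccc(Cl)c1
Why: Dakin-type Baeyer–Villiger oxidation; in an aldehyde flanked by two methoxy groups and para to an aryloxy group the electron-rich aryl migrates, and methanolysis of formate 4 releases the phenol.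

Step 3
Reactants: 5 2,6-dimethoxy-4-(2,4,6-trimethoxyphenoxy)phenol; 6 trichloroethylene
Product: 7 2-[(E)-1,2-dichloroethenyloxy]-1,3-dimethoxy-5-(2,4,6-trimethoxyphenoxy)benzene
Conditions: K2CO3, DMF, 70 °C
Reagents that add atoms: none
Why: Base converts 6 into dichloroacetylene in solution and anti addition of the phenoxide across it gives the (E)-dichlorovinyl ether; this is the standard entry to ynol ethers from phenols.

Step 4
Reactants: 7 2-[(E)-1,2-dichloroethenyloxy]-1,3-dimethoxy-5-(2,4,6-trimethoxyphenoxy)benzene
Product: 10 2-(ethynyloxy)-1,3-dimethoxy-5-(2,4,6-trimethoxyphenoxy)benzene, via chloroethynyl ether 8 (not isolated), via lithium acetylide 9 (not isolated)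
Conditions: n-BuLi (2.2 equiv), THF, −78 to −40 °C; then H2O, −78 °C
Reagents that add atoms: none
Why: Deprotonation and elimination of LiCl give 8, chlorine–lithium exchange gives 9 and water releases the terminal aryl ynol ether; both lithium steps run below the temperature at which n-BuLi metalates the oxygen-flanked ring positions.

Step 5
Reactants: 10 2-(ethynyloxy)-1,3-dimethoxy-5-(2,4,6-trimethoxyphenoxy)benzene
Product: 11 2-(1-bromoethenyloxy)-1,3-dimethoxy-5-(2,4,6-trimethoxyphenoxy)benzene
Conditions: TMSBr (1.05 equiv), MeOH (1.05 equiv), CH2Cl2, −78 °C; used crude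
Reagents that add atoms: bromotrimethylsilane, C[Si](C)(C)Br (delivers bromine as HBr formed with methanol)
Why: Markovnikov hydrobromination of an ynol ether; protonation at the terminal carbon gives an oxygen-stabilised cation that bromide captures at the oxygen-bearing carbon, and one equivalent of dry HBr at low temperature limits a second addition.

Step 6
Reactants: 11 2-(1-bromoethenyloxy)-1,3-dimethoxy-5-(2,4,6-trimethoxyphenoxy)benzene; 12 dimethyl squarate
Product: 15 racemic 4-(tert-butyldimethylsilyloxy)-2,3-dimethoxy-4-{1-[2,6-dimethoxy-4-(2,4,6-trimethoxyphenoxy)phenoxy]ethenyl}cyclobut-2-en-1-one, via vinyllithium 13 (not isolated), via lithium alkoxide 14 (not isolated)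
Conditions: t-BuLi (2.0 equiv), THF/Et2O, −78 °C; add to 12, THF, −78 °C; then TBSOTf, −78 to 0 °C
Reagents that add atoms: tert-butyldimethylsilyl trifluoromethanesulfonate, CC(C)(C)[Si](C)(C)OS(=O)(=O)C(F)(F)F
Why: Bromine–lithium exchange outruns ring metalation at −78 °C and gives the α-aryloxyvinyllithium regiospecifically; organolithiums add 1,2 to one carbonyl of squaric esters, and silylating the tertiary alkoxide before work-up avoids exposing the acid-sensitive hydroxy enol ether. The new stereocentre forms as a racemate and is lost in step 7.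

Step 7
Reactants: 15 racemic 4-(tert-butyldimethylsilyloxy)-2,3-dimethoxy-4-{1-[2,6-dimethoxy-4-(2,4,6-trimethoxyphenoxy)phenoxy]ethenyl}cyclobut-2-en-1-one
Product: 18 4-(tert-butyldimethylsilyloxy)-5-[2,6-dimethoxy-4-(2,4,6-trimethoxyphenoxy)phenoxy]-2,3-dimethoxyphenol (A–B–C trimer; ring C: C2-OTBS C3-OMe C4-OMe C5-OH), via dienylketene 16 (not isolated), via cyclohexadienone 17 (not isolated)
Conditions: toluene (degassed), 110 °C, argon
Reagents that add atoms: none
Why: Moore rearrangement. Heating opens the cyclobutenone C1–C4 bond in a conrotatory 4-electron process, and the silyloxy donor on C4 rotates outward, which places the aryloxyvinyl group beside the ketene in dienylketene 16. A thermal disrotatory 6-electron electrocyclization then joins the ketene carbon to the vinyl CH2, forming the C5–C6 bond and closing ring C as the carbocyclic cyclohexa-2,4-dienone 17, whose enolization gives phenol 18. The closest known reactions are the thermal ring expansions of 4-alkenyl-4-hydroxy-, 4-alkoxy- and 4-silyloxycyclobutenones made from squaric esters, including adducts of α-lithiated enol ethers. No stereocentre is formed and the one in 15 is destroyed, so the racemate suffices. The oxygen pattern needs no selectivity here because it is fixed by connectivity: C2 to C5 arrive oxygenated from the squarate, C1 carries the ring B ether and only C6 is CH. The two selectivities that matter are outward rotation of the capped oxygen, secured by its donor character, and the identity of the free para oxygen (C5–OH from the carbonyl, C2–OSi from the carbinol), secured by silylation before heating; the cap also excludes lactonisation of the ketene onto a free hydroxyl.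

Step 8
Reactants: 18 A–B–C trimer phenol (ring C: C2-OTBS, C5-OH)
Product: 19 tert-butyl{6-[2,6-dimethoxy-4-(2,4,6-trimethoxyphenoxy)phenoxy]-2,3,4-trimethoxyphenoxy}dimethylsilane (ring C: C2-OTBS C3-OMe C4-OMe C5-OMe)
Conditions: MeI, K2CO3, acetone, 40 °C, argon
Reagents that add atoms: iodomethane, CI
Why: Williamson methylation of the only free phenol, which is flanked by one methoxy group and C6–H; the doubly ortho-substituted aryl silyl ether is stable to K2CO3 in dry acetone.

Step 9
Reactants: 19 A–B–C trimer silyl ether; 2 4-fluoro-2,6-dimethoxybenzaldehyde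
Product: 20 4-{6-[2,6-dimethoxy-4-(2,4,6-trimethoxyphenoxy)phenoxy]-2,3,4-trimethoxyphenoxy}-2,6-dimethoxybenzaldehyde (A–B–C–D aldehyde)
Conditions: CsF, DMF, 100 °C, argon
Reagents that add atoms: none
Why: Fluoride-promoted desilylative SNAr; CsF unmasks the C2 phenoxide of ring C, which displaces the para-formyl-activated fluoride, and the fluoride released carries the chain, so the cap is removed in the bond-forming step.

Step 10
Reactants: 20 A–B–C–D aldehyde
Product: 22 4-{6-[2,6-dimethoxy-4-(2,4,6-trimethoxyphenoxy)phenoxy]-2,3,4-trimethoxyphenoxy}-2,6-dimethoxyphenol (A–B–C–D phenol), via aryl formate 21 (not isolated)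
Conditions: mCPBA, CH2Cl2, 0 °C to rt; NaHCO3 wash; then K2CO3 (cat.), MeOH, rt
Reagents that add atoms: 3-chloroperoxybenzoic acid, O=C(OO)c1cccc(Cl)c1
Why: Dakin-type Baeyer–Villiger oxidation as in step 2; the formyl group sits between two methoxy groups and para to an aryloxy group, so the aryl migrates.

Step 11
Reactants: 22 A–B–C–D phenol; 6 trichloroethylene
Product: 23 (E)-1,2-dichloroethenyl ether of 22 on the C4 oxygen of ring D
Conditions: K2CO3, DMF, 70 °C
Reagents that add atoms: none
Why: Phenoxide addition to dichloroacetylene formed in solution, as in step 3.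

Step 12
Reactants: 23 (E)-1,2-dichloroethenyl ether of 22
Product: 26 ethynyl ether of 22 on the C4 oxygen of ring D, via chloroethynyl ether 24 (not isolated), via lithium acetylide 25 (not isolated)
Conditions: n-BuLi (2.2 equiv), THF, −78 to −40 °C; then H2O, −78 °C
Reagents that add atoms: none
Why: Elimination and chlorine–lithium exchange as in step 4; the temperature is kept low because ring C now adds one more oxygen-flanked ring hydrogen.

Step 13
Reactants: 26 ethynyl ether of 22
Product: 27 1-bromoethenyl ether of 22 on the C4 oxygen of ring D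
Conditions: TMSBr (1.05 equiv), MeOH (1.05 equiv), CH2Cl2, −78 °C; used crude
Reagents that add atoms: bromotrimethylsilane, C[Si](C)(C)Br (delivers bromine as HBr formed with methanol)
Why: Markovnikov hydrobromination of the ynol ether as in step 5; the substrate holds only methyl and diaryl ethers, none of which respond to one equivalent of HBr at −78 °C.

Step 14
Reactants: 27 1-bromoethenyl ether of 22; 12 dimethyl squarate
Product: 30 racemic 4-(tert-butyldimethylsilyloxy)-2,3-dimethoxycyclobut-2-en-1-one bearing at C4 the 1-(aryloxy)ethenyl group whose aryl is the A–B–C–D tetramer bound through ring D C4–O, via vinyllithium 28 (not isolated), via lithium alkoxide 29 (not isolated)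
Conditions: t-BuLi (2.0 equiv), THF/Et2O, −78 °C; add to 12, THF, −78 °C; then TBSOTf, −78 to 0 °C
Reagents that add atoms: tert-butyldimethylsilyl trifluoromethanesulfonate, CC(C)(C)[Si](C)(C)OS(=O)(=O)C(F)(F)F
Why: Bromine–lithium exchange, 1,2-addition to the squarate and silylation of the alkoxide in the flask, as in step 6; the stereocentre is racemic and is lost in step 15.

Step 15
Reactants: 30 racemic silyl-capped squarate adduct of the tetramer
Product: 33 A–B–C–D–E pentamer phenol (ring E: C1 ether to ring D; C2-OTBS C3-OMe C4-OMe C5-OH), via dienylketene 31 (not isolated), via cyclohexadienone 32 (not isolated)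
Conditions: toluene (degassed), 110 °C, argon
Reagents that add atoms: none
Why: Second Moore rearrangement, building ring E exactly as step 7 builds ring C: conrotatory opening with the silyloxy group outward, 6-electron electrocyclization forming C5–C6 of ring E and enolization.

Step 16
Reactants: 33 A–B–C–D–E pentamer phenol
Product: 34 A–B–C–D–E pentamer silyl ether (ring E: C2-OTBS C3-OMe C4-OMe C5-OMe)
Conditions: MeI, K2CO3, acetone, 40 °C, argon
Reagents that add atoms: iodomethane, CI
Why: Williamson methylation of the single unhindered phenol, as in step 8.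

Step 17
Reactants: 34 A–B–C–D–E pentamer silyl ether; 2 4-fluoro-2,6-dimethoxybenzaldehyde
Product: 35 A–B–C–D–E–F hexamer aldehyde (ring F: 4-formyl-3,5-dimethoxyphenyl on the C2 oxygen of ring E)
Conditions: CsF, DMF, 100 °C, argon
Reagents that add atoms: none
Why: Fluoride-promoted desilylative SNAr as in step 9.

Step 18
Reactants: 35 A–B–C–D–E–F hexamer aldehyde
Product: 37 A–B–C–D–E–F hexamer phenol (ring F: 4-hydroxy-3,5-dimethoxyphenyl), via aryl formate 36 (not isolated)
Conditions: mCPBA, CH2Cl2, 0 °C to rt; NaHCO3 wash; then K2CO3 (cat.), MeOH, rt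
Reagents that add atoms: 3-chloroperoxybenzoic acid, O=C(OO)c1cccc(Cl)c1
Why: Dakin-type Baeyer–Villiger oxidation as in steps 2 and 10.

Step 19
Reactants: 37 A–B–C–D–E–F hexamer phenol; 38 5-iodo-1,2,3-trimethoxybenzene
Product: 39 octadecamethyl ether of the heptamer (all eighteen hydroxyls of the target as OMe)
Conditions: CuI (10 mol %), picolinic acid (20 mol %), K3PO4, DMSO, 90 °C, argon
Reagents that add atoms: none
Why: Ligand-accelerated Ullmann diaryl ether synthesis; the picolinic acid system is suited to 2,6-disubstituted phenols, and the iodide has no ortho substituent.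

Step 20
Reactants: 39 octadecamethyl ether of the heptamer
Product: 40 target heptamer, eighteen free hydroxyls (CNP0292517.0)
Conditions: BBr3 (excess), CH2Cl2, −78 °C to rt; then H2O, 0 °C, argon
Reagents that add atoms: none
Why: Lewis-acid cleavage of aryl methyl ethers; BBr3 binds each methoxy oxygen and bromide removes the methyl group as bromomethane, the diaryl ether bonds (sp2 carbon on both sides) are not cleaved, and water hydrolyses the aryl borates.

## Compound list

1 | 2,4,6-trimethoxyphenol | COc1cc(OC)c(O)c(OC)c1 | starting material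
2 | 4-fluoro-2,6-dimethoxybenzaldehyde | COc1cc(F)cc(OC)c1C=O | starting material
3 | 2,6-dimethoxy-4-(2,4,6-trimethoxyphenoxy)benzaldehyde | COc1cc(OC)c(Oc2cc(OC)c(C=O)c(OC)c2)c(OC)c1 | intermediate
4 | 2,6-dimethoxy-4-(2,4,6-trimethoxyphenoxy)phenyl formate (not isolated) | COc1cc(OC)c(Oc2cc(OC)c(OC=O)c(OC)c2)c(OC)c1 | intermediate
5 | 2,6-dimethoxy-4-(2,4,6-trimethoxyphenoxy)phenol (A–B phenol) | COc1cc(OC)c(Oc2cc(OC)c(O)c(OC)c2)c(OC)c1 | intermediate
6 | trichloroethylene | ClC=C(Cl)Cl | starting material
7 | 2-[(E)-1,2-dichloroethenyloxy]-1,3-dimethoxy-5-(2,4,6-trimethoxyphenoxy)benzene | COc1cc(OC)c(Oc2cc(OC)c(O/C(Cl)=C\Cl)c(OC)c2)c(OC)c1 | intermediate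
8 | 2-(chloroethynyloxy)-1,3-dimethoxy-5-(2,4,6-trimethoxyphenoxy)benzene (not isolated) | COc1cc(OC)c(Oc2cc(OC)c(OC#CCl)c(OC)c2)c(OC)c1 | intermediate
9 | lithium acetylide of 10 (not isolated) | COc1cc(OC)c(Oc2cc(OC)c(OC#C[Li])c(OC)c2)c(OC)c1 | intermediate
10 | 2-(ethynyloxy)-1,3-dimethoxy-5-(2,4,6-trimethoxyphenoxy)benzene | COc1cc(OC)c(Oc2cc(OC)c(OC#C)c(OC)c2)c(OC)c1 | intermediate
11 | 2-(1-bromoethenyloxy)-1,3-dimethoxy-5-(2,4,6-trimethoxyphenoxy)benzene | COc1cc(OC)c(Oc2cc(OC)c(OC(Br)=C)c(OC)c2)c(OC)c1 | intermediate
12 | dimethyl squarate (3,4-dimethoxycyclobut-3-ene-1,2-dione) | COC1=C(OC)C(=O)C1=O | starting material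
13 | {1-[2,6-dimethoxy-4-(2,4,6-trimethoxyphenoxy)phenoxy]ethenyl}lithium (not isolated) | COc1cc(OC)c(Oc2cc(OC)c(OC([Li])=C)c(OC)c2)c(OC)c1 | intermediate
14 | lithium alkoxide of the squarate adduct, racemic (not isolated) | COc1cc(OC)c(Oc2cc(OC)c(OC(=C)C3(O[Li])C(OC)=C(OC)C3=O)c(OC)c2)c(OC)c1 | intermediate
15 | racemic 4-(tert-butyldimethylsilyloxy)-2,3-dimethoxy-4-{1-[2,6-dimethoxy-4-(2,4,6-trimethoxyphenoxy)phenoxy]ethenyl}cyclobut-2-en-1-one | COc1cc(OC)c(Oc2cc(OC)c(OC(=C)C3(O[Si](C)(C)C(C)(C)C)C(OC)=C(OC)C3=O)c(OC)c2)c(OC)c1 | intermediate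
16 | (3Z)-5-aryloxy-4-(tert-butyldimethylsilyloxy)-2,3-dimethoxyhexa-1,3,5-trien-1-one, aryl = A–B unit (not isolated) | COc1cc(OC)c(Oc2cc(OC)c(OC(=C)/C(O[Si](C)(C)C(C)(C)C)=C(OC)\C(OC)=C=O)c(OC)c2)c(OC)c1 | intermediate
17 | 5-aryloxy-4-(tert-butyldimethylsilyloxy)-2,3-dimethoxycyclohexa-2,4-dien-1-one, aryl = A–B unit (not isolated) | COc1cc(OC)c(Oc2cc(OC)c(OC3=C(O[Si](C)(C)C(C)(C)C)C(OC)=C(OC)C(=O)C3)c(OC)c2)c(OC)c1 | intermediate
18 | 4-(tert-butyldimethylsilyloxy)-5-[2,6-dimethoxy-4-(2,4,6-trimethoxyphenoxy)phenoxy]-2,3-dimethoxyphenol (A–B–C trimer, ring C C5–OH free) | COc1cc(OC)c(Oc2cc(OC)c(Oc3cc(O)c(OC)c(OC)c3O[Si](C)(C)C(C)(C)C)c(OC)c2)c(OC)c1 | intermediate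
19 | tert-butyl{6-[2,6-dimethoxy-4-(2,4,6-trimethoxyphenoxy)phenoxy]-2,3,4-trimethoxyphenoxy}dimethylsilane | COc1cc(OC)c(Oc2cc(OC)c(Oc3cc(OC)c(OC)c(OC)c3O[Si](C)(C)C(C)(C)C)c(OC)c2)c(OC)c1 | intermediate
20 | A–B–C–D aldehyde (ring D 4-formyl-3,5-dimethoxyphenyl on ring C C2–O) | COc1cc(OC)c(Oc2cc(OC)c(Oc3cc(OC)c(OC)c(OC)c3Oc3cc(OC)c(C=O)c(OC)c3)c(OC)c2)c(OC)c1 | intermediate
21 | A–B–C–D aryl formate on ring D C4 (not isolated) | COc1cc(OC)c(Oc2cc(OC)c(Oc3cc(OC)c(OC)c(OC)c3Oc3cc(OC)c(OC=O)c(OC)c3)c(OC)c2)c(OC)c1 | intermediate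
22 | A–B–C–D phenol (ring D C4–OH) | COc1cc(OC)c(Oc2cc(OC)c(Oc3cc(OC)c(OC)c(OC)c3Oc3cc(OC)c(O)c(OC)c3)c(OC)c2)c(OC)c1 | intermediate
23 | (E)-1,2-dichloroethenyl ether of 22 | COc1cc(OC)c(Oc2cc(OC)c(Oc3cc(OC)c(OC)c(OC)c3Oc3cc(OC)c(O/C(Cl)=C\Cl)c(OC)c3)c(OC)c2)c(OC)c1 | intermediate
24 | chloroethynyl ether of 22 (not isolated) | COc1cc(OC)c(Oc2cc(OC)c(Oc3cc(OC)c(OC)c(OC)c3Oc3cc(OC)c(OC#CCl)c(OC)c3)c(OC)c2)c(OC)c1 | intermediate
25 | lithium acetylide of 26 (not isolated) | COc1cc(OC)c(Oc2cc(OC)c(Oc3cc(OC)c(OC)c(OC)c3Oc3cc(OC)c(OC#C[Li])c(OC)c3)c(OC)c2)c(OC)c1 | intermediate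
26 | ethynyl ether of 22 | COc1cc(OC)c(Oc2cc(OC)c(Oc3cc(OC)c(OC)c(OC)c3Oc3cc(OC)c(OC#C)c(OC)c3)c(OC)c2)c(OC)c1 | intermediate
27 | 1-bromoethenyl ether of 22 | COc1cc(OC)c(Oc2cc(OC)c(Oc3cc(OC)c(OC)c(OC)c3Oc3cc(OC)c(OC(Br)=C)c(OC)c3)c(OC)c2)c(OC)c1 | intermediate
28 | 1-lithioethenyl ether of 22 (not isolated) | COc1cc(OC)c(Oc2cc(OC)c(Oc3cc(OC)c(OC)c(OC)c3Oc3cc(OC)c(OC([Li])=C)c(OC)c3)c(OC)c2)c(OC)c1 | intermediate
29 | lithium alkoxide of the tetramer squarate adduct, racemic (not isolated) | COc1cc(OC)c(Oc2cc(OC)c(Oc3cc(OC)c(OC)c(OC)c3Oc3cc(OC)c(OC(=C)C4(O[Li])C(OC)=C(OC)C4=O)c(OC)c3)c(OC)c2)c(OC)c1 | intermediate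
30 | racemic 4-(tert-butyldimethylsilyloxy)-2,3-dimethoxy-4-[1-(tetramer aryloxy)ethenyl]cyclobut-2-en-1-one | COc1cc(OC)c(Oc2cc(OC)c(Oc3cc(OC)c(OC)c(OC)c3Oc3cc(OC)c(OC(=C)C4(O[Si](C)(C)C(C)(C)C)C(OC)=C(OC)C4=O)c(OC)c3)c(OC)c2)c(OC)c1 | intermediate
31 | (3Z)-dienylketene from 30 (not isolated) | COc1cc(OC)c(Oc2cc(OC)c(Oc3cc(OC)c(OC)c(OC)c3Oc3cc(OC)c(OC(=C)/C(O[Si](C)(C)C(C)(C)C)=C(OC)\C(OC)=C=O)c(OC)c3)c(OC)c2)c(OC)c1 | intermediate
32 | cyclohexa-2,4-dienone from 31 (not isolated) | COc1cc(OC)c(Oc2cc(OC)c(Oc3cc(OC)c(OC)c(OC)c3Oc3cc(OC)c(OC4=C(O[Si](C)(C)C(C)(C)C)C(OC)=C(OC)C(=O)C4)c(OC)c3)c(OC)c2)c(OC)c1 | intermediate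
33 | A–B–C–D–E pentamer phenol (ring E: C2-OTBS, C3/C4-OMe, C5-OH) | COc1cc(OC)c(Oc2cc(OC)c(Oc3cc(OC)c(OC)c(OC)c3Oc3cc(OC)c(Oc4cc(O)c(OC)c(OC)c4O[Si](C)(C)C(C)(C)C)c(OC)c3)c(OC)c2)c(OC)c1 | intermediate
34 | A–B–C–D–E pentamer silyl ether (ring E: C2-OTBS, C3/C4/C5-OMe) | COc1cc(OC)c(Oc2cc(OC)c(Oc3cc(OC)c(OC)c(OC)c3Oc3cc(OC)c(Oc4cc(OC)c(OC)c(OC)c4O[Si](C)(C)C(C)(C)C)c(OC)c3)c(OC)c2)c(OC)c1 | intermediate
35 | A–F hexamer aldehyde (ring F 4-formyl-3,5-dimethoxyphenyl) | COc1cc(OC)c(Oc2cc(OC)c(Oc3cc(OC)c(OC)c(OC)c3Oc3cc(OC)c(Oc4cc(OC)c(OC)c(OC)c4Oc4cc(OC)c(C=O)c(OC)c4)c(OC)c3)c(OC)c2)c(OC)c1 | intermediate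
36 | A–F hexamer aryl formate on ring F C4 (not isolated) | COc1cc(OC)c(Oc2cc(OC)c(Oc3cc(OC)c(OC)c(OC)c3Oc3cc(OC)c(Oc4cc(OC)c(OC)c(OC)c4Oc4cc(OC)c(OC=O)c(OC)c4)c(OC)c3)c(OC)c2)c(OC)c1 | intermediate
37 | A–F hexamer phenol (ring F C4–OH) | COc1cc(OC)c(Oc2cc(OC)c(Oc3cc(OC)c(OC)c(OC)c3Oc3cc(OC)c(Oc4cc(OC)c(OC)c(OC)c4Oc4cc(OC)c(O)c(OC)c4)c(OC)c3)c(OC)c2)c(OC)c1 | intermediate
38 | 5-iodo-1,2,3-trimethoxybenzene | COc1cc(I)cc(OC)c1OC | starting material
39 | octadecamethyl ether of the heptamer | COc1cc(OC)c(Oc2cc(OC)c(Oc3cc(OC)c(OC)c(OC)c3Oc3cc(OC)c(Oc4cc(OC)c(OC)c(OC)c4Oc4cc(OC)c(Oc5cc(OC)c(OC)c(OC)c5)c(OC)c4)c(OC)c3)c(OC)c2)c(OC)c1 | intermediate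
40 | target heptamer CNP0292517.0 (achiral) | Oc1cc(O)c(Oc2cc(O)c(Oc3cc(O)c(O)c(O)c3Oc3cc(O)c(Oc4cc(O)c(O)c(O)c4Oc4cc(O)c(Oc5cc(O)c(O)c(O)c5)c(O)c4)c(O)c3)c(O)c2)c(O)c1 | target

## Step count and risks

Total: 20 steps. Longest linear sequence: 20 steps (from 1 and 2 to 40; the route is fully linear).

**Step 7 (key step; step 15 repeats it).** The dienylketene may be diverted before it cyclises. The 6-electron closure has to bring a ketene carbon onto a vinyl group that carries a bulky 2,6-dimethoxyaryloxy substituent, and a slowed closure leaves time for ketene dimerisation or capture by traces of water or by the phenolic product. Hydrolysis of the enol ether before ring opening, and air oxidation of the electron-rich phenol formed, are further losses.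
Fallback: ring C is brought in preformed, starting from 5 and rejoining at 20. Commercial 2,3,4-trimethoxyphenol is brominated ortho to the hydroxyl (NBS, MeCN, 0 °C; the para position is blocked) to 6-bromo-2,3,4-trimethoxyphenol F1. Benzylation (BnBr, K2CO3, DMF) gives 2-(benzyloxy)-1-bromo-3,4,5-trimethoxybenzene F2. Ullmann coupling of F2 with 5 (CuI, picolinic acid, K3PO4, DMSO, 110 °C) gives the A–B–C trimer benzyl ether F3. Hydrogenolysis (H2, Pd/C, EtOAc) gives the A–B–C trimer C2-phenol F4, and its SNAr with 2 (K2CO3, DMF, 110 °C) gives 20.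

**Step 5 (step 13 repeats it).** A second addition of HBr, or hydrolysis of the α-bromo enol ether during handling, would consume the bromide. In step 6 the alkyllithium may also remove a vinyl hydrogen and eliminate LiBr back to the acetylide instead of exchanging.
Fallback: from 10, hydrostannation with Bu3SnH under Pd(PPh3)4 catalysis, which places tin on the oxygen-bearing carbon of ynol ethers, gives tributyl{1-[2,6-dimethoxy-4-(2,4,6-trimethoxyphenoxy)phenoxy]ethenyl}stannane F5. This stannane is stable and can be purified. Tin–lithium exchange (n-BuLi, THF, −78 °C) gives 13, which is taken on through 14 to 15 as in step 6.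

**Step 17 (step 9 carries the same risk on a smaller substrate).** Attack of the doubly ortho-substituted phenoxide on the fluoride of 2 may be too slow; the two methoxy groups of 2 also weaken the activating effect of the formyl group. The unmasked electron-rich phenoxide and the aldehyde would then degrade at 100 °C before coupling.
Fallback: from 34, desilylation (Bu4NF, THF, 0 °C) gives the A–B–C–D–E pentamer C2-phenol F6. Copper-catalysed coupling of F6 with commercial 4-bromo-2,6-dimethoxybenzaldehyde (CuI, picolinic acid, K3PO4, DMSO, 100 °C) gives 35. Oxidative addition at the electron-poor bromide replaces the addition–elimination step. For step 9 the same recourse would run from 19 through F4 to 20.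

**Step 19.** Copper insertion into the electron-rich iodide 38 is slow, and the large 2,6-dimethoxyphenoxide of 37 binds copper poorly. Reduction of 38 to 1,2,3-trimethoxybenzene could then outpace coupling.
Fallback: from 37, SNAr with 2 (K2CO3, DMF, 110 °C) gives the heptamer aldehyde F7 (ring G 4-formyl-3,5-dimethoxyphenyl). Dakin oxidation (mCPBA, then K2CO3, MeOH) through the heptamer aryl formate F8 gives the heptamer phenol F9 (ring G 4-hydroxy-3,5-dimethoxyphenyl). Treating F9 with BBr3 under the conditions of step 20 gives 40 directly, since ring G needs no methyl group at C4.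

**Step 20.** Cleavage may stop short at some of the eighteen sites as polyborate intermediates precipitate, leaving partial methyl ethers that are hard to separate from a very polar product. The free pyrogallol-type rings may also oxidise during isolation.
Fallback: from 39, after the BBr3 treatment the crude polyphenol is acetylated without purification (Ac2O, pyridine, argon) to the octadecaacetate F10. F10 can be chromatographed, which allows under-cleaved material to be separated and resubmitted. Deacetylation of F10 (NaOMe, MeOH, argon; acidic resin work-up) releases 40.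

## Further compounds

F1 | step 7 | 6-bromo-2,3,4-trimethoxyphenol | COc1cc(Br)c(O)c(OC)c1OC
F2 | step 7 | 2-(benzyloxy)-1-bromo-3,4,5-trimethoxybenzene | COc1cc(Br)c(OCc2ccccc2)c(OC)c1OC
F3 | step 7 | A–B–C trimer benzyl ether (ring C: C2-OBn, C3/C4/C5-OMe) | COc1cc(OC)c(Oc2cc(OC)c(Oc3cc(OC)c(OC)c(OC)c3OCc3ccccc3)c(OC)c2)c(OC)c1
F4 | step 7 | A–B–C trimer C2-phenol (ring C: C2-OH, C3/C4/C5-OMe) | COc1cc(OC)c(Oc2cc(OC)c(Oc3cc(OC)c(OC)c(OC)c3O)c(OC)c2)c(OC)c1
F5 | step 5 | tributyl{1-[2,6-dimethoxy-4-(2,4,6-trimethoxyphenoxy)phenoxy]ethenyl}stannane | COc1cc(OC)c(Oc2cc(OC)c(OC(=C)[Sn](CCCC)(CCCC)CCCC)c(OC)c2)c(OC)c1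
F6 | step 17 | A–B–C–D–E pentamer C2-phenol (ring E: C2-OH, C3/C4/C5-OMe) | COc1cc(OC)c(Oc2cc(OC)c(Oc3cc(OC)c(OC)c(OC)c3Oc3cc(OC)c(Oc4cc(OC)c(OC)c(OC)c4O)c(OC)c3)c(OC)c2)c(OC)c1
F7 | step 19 | heptamer aldehyde (ring G 4-formyl-3,5-dimethoxyphenyl) | COc1cc(OC)c(Oc2cc(OC)c(Oc3cc(OC)c(OC)c(OC)c3Oc3cc(OC)c(Oc4cc(OC)c(OC)c(OC)c4Oc4cc(OC)c(Oc5cc(OC)c(C=O)c(OC)c5)c(OC)c4)c(OC)c3)c(OC)c2)c(OC)c1
F8 | step 19 | heptamer aryl formate on ring G C4 | COc1cc(OC)c(Oc2cc(OC)c(Oc3cc(OC)c(OC)c(OC)c3Oc3cc(OC)c(Oc4cc(OC)c(OC)c(OC)c4Oc4cc(OC)c(Oc5cc(OC)c(OC=O)c(OC)c5)c(OC)c4)c(OC)c3)c(OC)c2)c(OC)c1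
F9 | step 19 | heptamer phenol (ring G 4-hydroxy-3,5-dimethoxyphenyl) | COc1cc(OC)c(Oc2cc(OC)c(Oc3cc(OC)c(OC)c(OC)c3Oc3cc(OC)c(Oc4cc(OC)c(OC)c(OC)c4Oc4cc(OC)c(Oc5cc(OC)c(O)c(OC)c5)c(OC)c4)c(OC)c3)c(OC)c2)c(OC)c1
F10 | step 20 | octadecaacetate of 40 | CC(=O)Oc1cc(OC(C)=O)c(Oc2cc(OC(C)=O)c(Oc3cc(OC(C)=O)c(OC(C)=O)c(OC(C)=O)c3Oc3cc(OC(C)=O)c(Oc4cc(OC(C)=O)c(OC(C)=O)c(OC(C)=O)c4Oc4cc(OC(C)=O)c(Oc5cc(OC(C)=O)c(OC(C)=O)c(OC(C)=O)c5)c(OC(C)=O)c4)c(OC(C)=O)c3)c(OC(C)=O)c2)c(OC(C)=O)c1
A1 | alternative 1 | cyclopentadienylruthenium hexafluorophosphate complex of 1,2-dichloro-3,4,5-trimethoxybenzene | COc1cc(Cl)c(Cl)c(OC)c1OC.[cH-]1cccc1.[Ru+2].F[P-](F)(F)(F)(F)F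
A2 | alternative 1 | D–E–F–G tetramer phenol (ring D C1–OH, all other oxygens as OMe) | Oc1cc(OC)c(Oc2cc(OC)c(OC)c(OC)c2Oc2cc(OC)c(Oc3cc(OC)c(OC)c(OC)c3)c(OC)c2)c(OC)c1
A3 | alternative 1 | permethylated heptamer as its cyclopentadienylruthenium hexafluorophosphate complex on ring C | COc1cc(OC)c(Oc2cc(OC)c(Oc3cc(OC)c(OC)c(OC)c3Oc3cc(OC)c(Oc4cc(OC)c(OC)c(OC)c4Oc4cc(OC)c(Oc5cc(OC)c(OC)c(OC)c5)c(OC)c4)c(OC)c3)c(OC)c2)c(OC)c1.[cH-]1cccc1.[Ru+2].F[P-](F)(F)(F)(F)F
A4 | alternative 2 | dimethyl 2-aryloxy-3,5-dioxoheptanedioate, aryl = permethylated B–G hexamer | COC(=O)C(Oc1cc(OC)c(Oc2cc(OC)c(OC)c(OC)c2Oc2cc(OC)c(Oc3cc(OC)c(OC)c(OC)c3Oc3cc(OC)c(Oc4cc(OC)c(OC)c(OC)c4)c(OC)c3)c(OC)c2)c(OC)c1)C(=O)CC(=O)CC(=O)OC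
A5 | alternative 2 | heptamer with ring A as free triol bearing a methyl ester, rings B–G as methyl ethers | COC(=O)c1c(O)cc(O)c(Oc2cc(OC)c(Oc3cc(OC)c(OC)c(OC)c3Oc3cc(OC)c(Oc4cc(OC)c(OC)c(OC)c4Oc4cc(OC)c(Oc5cc(OC)c(OC)c(OC)c5)c(OC)c4)c(OC)c3)c(OC)c2)c1O
A6 | alternative 3 | ethynyl ether of the A–B–C trimer on ring C C2–O | COc1cc(OC)c(Oc2cc(OC)c(Oc3cc(OC)c(OC)c(OC)c3OC#C)c(OC)c2)c(OC)c1
A7 | alternative 3 | racemic 4-aryloxy-3-ethoxycyclobut-2-en-1-one, aryl = E–F–G trimer bound through ring E C1–O | CCOC1=CC(=O)C1Oc1cc(OC)c(OC)c(OC)c1Oc1cc(OC)c(Oc2cc(OC)c(OC)c(OC)c2)c(OC)c1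
A8 | alternative 3 | heptamer with ring D as 3-hydroxy-5-ethoxy, all other hydroxyls as methyl ethers | COc1cc(OC)c(Oc2cc(OC)c(Oc3cc(OC)c(OC)c(OC)c3Oc3cc(O)c(Oc4cc(OC)c(OC)c(OC)c4Oc4cc(OC)c(Oc5cc(OC)c(OC)c(OC)c5)c(OC)c4)c(OCC)c3)c(OC)c2)c(OC)c1
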